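I wanted to know how much of the substrate had become target by the end of the run, and whether the flask was still moving then.

    substrate + free catalyst → catalyst intermediate A (k1 = 240 M⁻¹ h⁻¹)
    coupling partner + catalyst intermediate A → catalyst intermediate B (k2 = 1200 M⁻¹ h⁻¹)
    catalyst intermediate B → free catalyst + target (k3 = 4.5 h⁻¹)
    gas ⇌ coupling partner, rate k4*(csat - [coupling partner]) (k4 = 0.24 h⁻¹, csat = 3.4 mM)
    substrate + target → side product (k5 = 2.3 M⁻¹ h⁻¹)
    coupling partner + free catalyst → spent catalyst (k6 = 15 M⁻¹ h⁻¹)

substrate 20 mM; gas 3.4 mM (held); free catalyst 1.0 mM; time 15 d

* which holds at 15 d: what has brought the reaction to rest, or that it has not come to rest (it is still moving / all of the substrate has reacted)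
* target at 15 d, in percent of the substrate charged

- a species is counted by the substrate in it: one side product counts as two
- at the start none of coupling partner is dissolved
- the reaction counts as stopped when no species that holds the substrate changes by six tenths of a point or more over the second half of the time
- run time (flask): 15 d

I ordered the clocks from fast to slow. Catalyst intermediate B gave up target with a half-life of 9.24 min. Substrate took free catalyst with a half-life of 2.89 h, the other concentrations held at their charge. Target's half-life by step 5, with substrate as charged, was 0.63 d. The gas came last: at most 0.816 mM h⁻¹ of coupling partner could dissolve, so a round for each substrate charged took 1.02 d at that ceiling. Step 1 as charged could run at 4.80 mM h⁻¹, faster than that ceiling, so I took gas transfer as the rate-limiting step. Target's half-life fell inside the feeding time, so the loss had to be reckoned. With substrate as charged, free catalyst met substrate 94.1 times faster than saturated coupling partner, against 20.0 rounds for each catalyst charged, so I expected the substrate to go first.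

Step 5 at the even mix, half the charge substrate and half target: 0.230 mM h⁻¹

Feed ceiling over that rate: 3.55

This is my even ratio, a kind of selectivity factor: at one, with the feed at its ceiling and the mix even, target is eaten as fast as it is made. With substrate falling and target rising in straight lines, the product of substrate and target averages 0.667 of its even value, giving 0.188 side events per round. Each round makes one target; each side event removes one target and one substrate.

Target share: (1 − 0.188) / (1 + 0.188) = 68.4%

I knowingly left two errors in it, pulling opposite ways: the feed taken at its ceiling, and target counted as if never eaten.

The forecast gave 63% and all of the substrate has reacted, saying “Gas transfer limits the catalytic cycle to about 0.6 mM/h”. The flask gave 68.0% at 15 d, and all of the substrate has reacted.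

Target in this flask was made 4.05 times faster than used up at 0.691 d; that describes the rates of one moment, whereas my even ratio of 3.55 rests on the ceiling and the even mix, so the two are different quantities. In the neighbouring flask with 80 mM of substrate, step 5 at the even mix came to 3.68 mM h⁻¹ against the same ceiling, so my even ratio fell to 0.222, below one. That flask ended with target at 21.6% and side product at 78.4%.

Its constants were set for the occasion; what happens was integrated by code.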